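**What is known**

| flask | substrate | partner | free catalyst | remark | time |
|---|---|---|---|---|---|
| autumn | 7.9 mM | 20 mM | 2 mM | run made earlier |  |
| noon | 31 mM | 20 mM | 2 mM | run made earlier |  |
| spring | 95 mM | 20 mM | 2 mM | run made earlier |  |
| grey | 10 mM | 20.0 mM | 2.0 mM |  | 20 min |
| ochre | 20 mM | 20.0 mM | 2.0 mM |  | 20 min |
| green | 40 mM | 20.0 mM | 2.0 mM |  | 20 min |
| teal | 80 mM | 20.0 mM | 2.0 mM |  | 20 min |

| run | time / min | target / % |
|---|---|---|
| autumn | 3.00 | 28.6 |
| autumn | 6.00 | 49.3 |
| autumn | 8.00 | 52.5 |
| autumn | 12.0 | 48.5 |
| autumn | 15.0 | 41.1 |
| noon | 3.00 | 13.1 |
| noon | 6.00 | 25.4 |
| noon | 8.00 | 30.5 |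
| noon | 12.0 | 41.0 |
| noon | 15.0 | 46.2 |
| spring | 3.00 | 5.5 |
| spring | 6.00 | 9.5 |
| spring | 8.00 | 12.3 |
| spring | 12.0 | 14.5 |
| spring | 15.0 | 17.7 |

(standard deviation of a reading: 1 percentage point)

- the earlier runs were read with a standard deviation of 1 percentage point
- steps under discussion: partner + catalyst intermediate A <-> catalyst intermediate B; substrate + free catalyst -> catalyst intermediate A; partner + free catalyst + target -> free catalyst + over-reaction product; catalyst intermediate B -> free catalyst + target
- "hardly changes" means that all values lie within two and a half points (for a concentration: within two and a half percent of the largest)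

- amount of target at the end, in percent of the substrate charged for grey, ochre, green, teal, in this order
- the course of these numbers from the first flask to the last (rises all the way / hardly changes / falls, then rises / falls all the way / rises, then falls)

1. A leftover opens the argument. At 15.0 min the spring run holds 16.8 mM of target from 95 mM of substrate, so 78.2 mM of that substrate has not ended as target.

2. The steps under discussion take one substrate and one partner into each target, and free catalyst comes back when target is released. The amounts to compare are therefore the two charges. For teal their ratio is 25.0 %, the partner ceiling Y: partner charge over substrate charge, which caps target in percent of the substrate charged. Where Y is below 100 %, partner is the limiting reagent.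

3. Y is 200 % for grey and 100 % for ochre, so substrate caps those flasks at its own charge. For green Y is 50.0 %.

4. Late in the spring run target grows by about 0.733 mM min⁻¹, a pace read off scattered readings. Held steady, that pace covers the remaining 3.19 mM up to the partner charge in 4.35 min, which is shorter than the 5.00 min from that reading to the asked time. That is an estimate, not an event: the reckoning here does not expect the pace to hold while partner is consumed, so it expects target in the spring run to come near the partner charge and stay short of it.

5. The autumn run reads 52.5 % at 8.00 min but a lower 41.1 % at 15.0 min, so target is also consumed. The reckoning here therefore expects grey to end below ochre, then green and teal just under Y: rises, then falls.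

**The forecast**

The forecast gives 38 %, 52 %, 41 % and 22 %, and the shape rises, then falls. Its ground: “Partner is consumed once per target and again per over-reaction, so 20 mM caps the target at under 20 mM.”

**The result**

The flasks give 41.6 %, 66.6 %, 42.4 % and 22.7 %: rises, then falls.

    partner + catalyst intermediate A ⇌ catalyst intermediate B (K = 820 M⁻¹, k = 130 M⁻¹ min⁻¹)
    substrate + free catalyst → catalyst intermediate A (k = 217 M⁻¹ min⁻¹)
    partner + free catalyst + target → free catalyst + over-reaction product (k = 5970 M⁻² min⁻¹)
    catalyst intermediate B → free catalyst + target (k = 1.56 min⁻¹)

Forecast and flask part at ochre, 52 % against 66.6 %. Teal ends at 22.7 %, below its Y of 25.0 %, with 4.1 % of its partner left. Consuming partner costs teal 14 percentage points: with partner held at its charge teal reaches 36.4 %, though that effect is 18 % of what is missing. Each over-reaction product carries two partners, so green at 200 min, with 44.8 % target and 2.59 % over-reaction product, accounts for 50.0 % against its Y of 50.0 %.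

All runs were computed with constants of no real substance.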